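**Retrosynthetic overview**

- The target is reached by desilylation and ester reduction of a (2S)-flavan that carries the C8 side chain as its (E)-methyl enoate (a higher oxidation level, inert to acid) and the 4'-OH as a TIPS ether.
- Ring C is the only ring made in the route (rings A and B are bought): a chiral phosphoric acid catalysed oxa-[4+2] joins an ortho-quinone methide of ring A (O1, C8a, C4a, C4) to a 2-vinylphenol of ring B (C2, C3), forming C3–C4, O1–C2 and the C2 stereocentre in one operation.
- Enabling feature: in ring A the phenol oxygen O1 on C8a sits ortho to the benzylic carbon C4, and the C7 methoxy is para to C4a, so the 2-hydroxy-4-methoxybenzyl alcohol ionises easily to the quinone methide. In ring B the free 2'-OH ortho to the C2 attachment docks the styrene on the chiral acid, and the 4'-oxygen makes the vinyl group nucleophilic.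
- Ring A fragment: 2-hydroxy-4-methoxybenzaldehyde, O-allylation, Claisen rearrangement to C3 (the future C8), E-selective cross-metathesis with methyl methacrylate, aldehyde reduction. Ring B fragment: 2,4-dihydroxybenzaldehyde, 4-O-silylation, Wittig methylenation.

Key step: step 7

Remark on numbering: chroman numbering (O1, C2, C3, C4, C4a, C5 to C8, C8a; ring B primed) is used throughout, also for the fragment atoms that become these positions.

Assumption: the sense of induction of the chiral phosphoric acid in step 7 cannot be predicted with certainty. The (R)-catalyst is written; if a first small run shows the opposite sense, its (S)-antipode is used with nothing else changed.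

**Route**

Step 1
Reactants: 1 2-hydroxy-4-methoxybenzaldehyde; 2 allyl bromide
Product: 3 4-methoxy-2-(prop-2-en-1-yloxy)benzaldehyde
Conditions: K2CO3, DMF, 60 °C
Reagents that add atoms: allyl bromide 2, C=CCBr
Why: Williamson ether synthesis, in which the phenoxide formed by K2CO3 in DMF displaces bromide from the reactive allylic halide (SN2).

Step 2
Reactants: 3 4-methoxy-2-(prop-2-en-1-yloxy)benzaldehyde
Product: 4 2-hydroxy-4-methoxy-3-(prop-2-en-1-yl)benzaldehyde
Conditions: PhNEt2, 195 °C, sealed tube
Reagents that add atoms: none
Why: aromatic Claisen rearrangement ([3,3]-sigmatropic shift, then tautomerisation), in which one of the two positions ortho to the ether oxygen carries the formyl group, so the allyl group can only arrive at C3 between the two oxygens, the future C8.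

Step 3
Reactants: 4 2-hydroxy-4-methoxy-3-(prop-2-en-1-yl)benzaldehyde; 5 methyl methacrylate
Product: 6 methyl (2E)-4-(3-formyl-2-hydroxy-6-methoxyphenyl)-2-methylbut-2-enoate
Conditions: second-generation Hoveyda–Grubbs catalyst RuCl2(H2IMes)(=CH-C6H4-2-OiPr) (5 mol %), 1,4-benzoquinone (10 mol %), 5 (10 equiv), CH2Cl2, 40 °C
Reagents that add atoms: methyl methacrylate 5, C=C(C)C(=O)OC
Why: olefin cross-metathesis of a terminal allyl arene with a 1,1-disubstituted acrylate that does not homodimerise, in which the trisubstituted enoate should form under thermodynamic control as the E isomer (ester trans to the benzylic CH2) and benzoquinone suppresses double-bond migration by ruthenium hydrides.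

Step 4
Reactants: 6 methyl (2E)-4-(3-formyl-2-hydroxy-6-methoxyphenyl)-2-methylbut-2-enoate
Product: 7 methyl (2E)-4-[2-hydroxy-3-(hydroxymethyl)-6-methoxyphenyl]-2-methylbut-2-enoate
Conditions: NaBH4, CeCl3·7H2O, MeOH, −20 °C; pH 7 phosphate buffer
Reagents that add atoms: none
Why: chemoselective 1,2-reduction of the aldehyde under Luche conditions, which leave the enoate untouched and keep the medium near neutral and cold so that the phenol does not add to the enoate and the acid-labile benzylic alcohol is not ionised.

Step 5
Reactants: 8 2,4-dihydroxybenzaldehyde; 9 chlorotriisopropylsilane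
Product: 10 2-hydroxy-4-[(triisopropylsilyl)oxy]benzaldehyde
Conditions: imidazole, CH2Cl2, 0 °C
Reagents that add atoms: chlorotriisopropylsilane 9, CC(C)[Si](Cl)(C(C)C)C(C)C
Why: selective silylation of the more acidic, unchelated 4-OH, since the 2-OH is held in a hydrogen bond to the formyl group and is hindered toward the bulky silyl chloride.

Step 6
Reactants: 10 2-hydroxy-4-[(triisopropylsilyl)oxy]benzaldehyde; 11 methyltriphenylphosphonium bromide
Product: 12 2-ethenyl-5-[(triisopropylsilyl)oxy]phenol
Conditions: 11 (2.3 equiv), NaN(SiMe3)2 (2.3 equiv), THF, 0 °C to rt; aqueous NH4Cl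
Reagents that add atoms: methyltriphenylphosphonium bromide 11, C[P+](c1ccccc1)(c1ccccc1)c1ccccc1.[Br-]
Why: Wittig methylenation, in which one equivalent of ylide is spent on the phenol, a second converts the aldehyde to the vinyl group, and the bulky TIPS aryl ether should survive the non-nucleophilic amide base.

Step 7
Reactants: 7 methyl (2E)-4-[2-hydroxy-3-(hydroxymethyl)-6-methoxyphenyl]-2-methylbut-2-enoate; 12 2-ethenyl-5-[(triisopropylsilyl)oxy]phenol
Product: 14 methyl (2E)-4-[(2S)-2-{2-hydroxy-4-[(triisopropylsilyl)oxy]phenyl}-7-methoxy-3,4-dihydro-2H-chromen-8-yl]-2-methylbut-2-enoate, via ortho-quinone methide 13 (not isolated)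
Conditions: (R)-3,3'-bis(2,4,6-triisopropylphenyl)-1,1'-binaphthyl-2,2'-diyl hydrogen phosphate (10 mol %), 4 Å molecular sieves, toluene, 30 °C, 7 added over 6 h to 12 (2 equiv); then Et3N
Reagents that add atoms: none
Why: Proposed new method: the chiral phosphoric acid protonates the benzylic hydroxyl of 7, water leaves with the help of the para C7 methoxy group and the ortho phenol, and ortho-quinone methide 13 stays hydrogen-bonded through its carbonyl oxygen to the P–OH of the catalyst while the phosphoryl oxygen binds the 2'-OH of 12. Inside this complex an inverse-electron-demand oxa-[4+2] cycloaddition (hetero-Diels–Alder) should take place in a concerted but asynchronous way, the terminal vinyl carbon of 12 bonding to the methide carbon (C3–C4) ahead of closure of the carbonyl oxygen on the benzylic carbon (O1–C2). The closest known reaction type is the chiral phosphoric acid catalysed [4+2] cycloaddition of ortho-quinone methides from ortho-hydroxybenzhydrols with ortho-hydroxystyrenes, together with the thermal racemic ortho-quinone methide/styrene route to flavans; new here are a methide without a substituent at its terminus and a product whose only stereocentre lies on the carbon that came from the styrene. Ring C is closed by intermolecular [4+2] annulation, four atoms (O1, C8a, C4a, C4) coming from 13 and two (C2, C3) from 12, and no other ring is formed. The C2 stereocentre is set by the catalyst, whose binaphthyl pocket with its 2,4,6-triisopropylphenyl groups shields one face of the hydrogen-bonded styrene, and the antipode that gives 2S is the one used. The step needs regioselectivity (oxygen to the benzylic carbon), which the 2'-OH and 4'-silyloxy donors secure by stabilising positive charge at C2, and chemoselectivity over oligomerisation of 13, dimerisation of 12 and C-alkylation of ring B, which slow addition of 7 to an excess of 12 and the acid-inert enoate side chain are meant to secure.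

Step 8
Reactants: 14 methyl (2E)-4-[(2S)-2-{2-hydroxy-4-[(triisopropylsilyl)oxy]phenyl}-7-methoxy-3,4-dihydro-2H-chromen-8-yl]-2-methylbut-2-enoate
Product: 15 (2E)-4-[(2S)-2-{2-hydroxy-4-[(triisopropylsilyl)oxy]phenyl}-7-methoxy-3,4-dihydro-2H-chromen-8-yl]-2-methylbut-2-en-1-ol
Conditions: i-Bu2AlH (4.5 equiv), CH2Cl2, −78 °C; then MeOH, aqueous potassium sodium tartrate
Reagents that add atoms: none
Why: 1,2-reduction of the α,β-unsaturated ester to the allylic alcohol by i-Bu2AlH with retention of the E geometry, the aryl silyl ether and the benzylic O1–C2 bond being inert at −78 °C so that C2 is not touched.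

Step 9
Reactants: 15 (2E)-4-[(2S)-2-{2-hydroxy-4-[(triisopropylsilyl)oxy]phenyl}-7-methoxy-3,4-dihydro-2H-chromen-8-yl]-2-methylbut-2-en-1-ol
Product: 16 4-[(2S)-8-[(2E)-4-hydroxy-3-methylbut-2-en-1-yl]-7-methoxy-3,4-dihydro-2H-chromen-2-yl]benzene-1,3-diol (morusyunnansin E)
Conditions: Bu4NF, AcOH (1:1), THF, 0 °C
Reagents that add atoms: none
Why: fluoride-mediated cleavage of the aryl silyl ether, buffered with acetic acid so that no free phenoxide can open the O1–C2 bond and the C2 configuration is kept.

**Compound list**

1 | 2-hydroxy-4-methoxybenzaldehyde | COc1ccc(C=O)c(O)c1 | starting material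
2 | allyl bromide (3-bromoprop-1-ene) | C=CCBr | starting material
3 | 4-methoxy-2-(prop-2-en-1-yloxy)benzaldehyde | COc1ccc(C=O)c(OCC=C)c1 | intermediate
4 | 2-hydroxy-4-methoxy-3-(prop-2-en-1-yl)benzaldehyde | COc1ccc(C=O)c(O)c1CC=C | intermediate
5 | methyl methacrylate | C=C(C)C(=O)OC | starting material
6 | methyl (2E)-4-(3-formyl-2-hydroxy-6-methoxyphenyl)-2-methylbut-2-enoate | COc1ccc(C=O)c(O)c1C/C=C(\C)C(=O)OC | intermediate
7 | methyl (2E)-4-[2-hydroxy-3-(hydroxymethyl)-6-methoxyphenyl]-2-methylbut-2-enoate | COc1ccc(CO)c(O)c1C/C=C(\C)C(=O)OC | intermediate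
8 | 2,4-dihydroxybenzaldehyde | O=Cc1ccc(O)cc1O | starting material
9 | chlorotriisopropylsilane | CC(C)[Si](Cl)(C(C)C)C(C)C | starting material
10 | 2-hydroxy-4-[(triisopropylsilyl)oxy]benzaldehyde | CC(C)[Si](Oc1ccc(C=O)c(O)c1)(C(C)C)C(C)C | intermediate
11 | methyltriphenylphosphonium bromide | C[P+](c1ccccc1)(c1ccccc1)c1ccccc1.[Br-] | starting material
12 | 2-ethenyl-5-[(triisopropylsilyl)oxy]phenol | C=Cc1ccc(O[Si](C(C)C)(C(C)C)C(C)C)cc1O | intermediate
13 | methyl (2E)-4-(2-methoxy-5-methylidene-6-oxocyclohexa-1,3-dien-1-yl)-2-methylbut-2-enoate (ortho-quinone methide, not isolated) | C=C1C=CC(OC)=C(C/C=C(\C)C(=O)OC)C1=O | intermediate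
14 | methyl (2E)-4-[(2S)-2-{2-hydroxy-4-[(triisopropylsilyl)oxy]phenyl}-7-methoxy-3,4-dihydro-2H-chromen-8-yl]-2-methylbut-2-enoate | COc1ccc2c(c1C/C=C(\C)C(=O)OC)O[C@H](c1ccc(O[Si](C(C)C)(C(C)C)C(C)C)cc1O)CC2 | intermediate
15 | (2E)-4-[(2S)-2-{2-hydroxy-4-[(triisopropylsilyl)oxy]phenyl}-7-methoxy-3,4-dihydro-2H-chromen-8-yl]-2-methylbut-2-en-1-ol | COc1ccc2c(c1C/C=C(\C)CO)O[C@H](c1ccc(O[Si](C(C)C)(C(C)C)C(C)C)cc1O)CC2 | intermediate
16 | 4-[(2S)-8-[(2E)-4-hydroxy-3-methylbut-2-en-1-yl]-7-methoxy-3,4-dihydro-2H-chromen-2-yl]benzene-1,3-diol (morusyunnansin E) | COc1ccc2c(c1C/C=C(\C)CO)O[C@H](c1ccc(O)cc1O)CC2 | target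

**Step count and risks**

Total step count: 9. Longest linear sequence: 7 steps (steps 1, 2, 3, 4, 7, 8, 9).

The three steps most likely to fail:

1. Step 7 (the proposed new method). What may go wrong:
- slow ionisation of the primary benzylic alcohol under the chiral acid;
- self-condensation of the quinone methide with ring A of unreacted 7;
- C-alkylation of the resorcinol-type ring B, or acid-induced dimerisation of the vinylphenol;
- poor facial selectivity with a methide that has no substituent at its terminus;
- loss of enantiomeric purity by reversible acid-mediated opening of the O1–C2 bond if the product stays with the catalyst too long.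

Fallback (known chemistry): it sets out from 7 and 12 and comes back at 14. Compounds 7 and 12 (2 equiv) are heated without acid in toluene (sealed tube, about 130 °C, a little BHT as radical inhibitor). Thermal loss of water from the salicyl alcohol gives 13, which the styrene traps in an uncatalysed hetero-Diels–Alder reaction of the same regiochemistry to give racemic methyl (2E)-4-[2-{2-hydroxy-4-[(triisopropylsilyl)oxy]phenyl}-7-methoxy-3,4-dihydro-2H-chromen-8-yl]-2-methylbut-2-enoate F1. Preparative HPLC on a chiral stationary phase (amylose tris(3,5-dimethylphenylcarbamate), hexane/2-propanol) should then separate 14 from its mirror image, methyl (2E)-4-[(2R)-2-{2-hydroxy-4-[(triisopropylsilyl)oxy]phenyl}-7-methoxy-3,4-dihydro-2H-chromen-8-yl]-2-methylbut-2-enoate F2, which is set aside. Stereocontrol by catalysis is thus replaced by resolution.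

2. Step 3. What may go wrong: migration of the allyl double bond into conjugation with the ring before metathesis, and slow turnover with the 1,1-disubstituted partner, so that conversion stalls or the E geometry is not reached cleanly.

Fallback: it sets out from 4 and comes back at 6, building the trisubstituted alkene by olefination instead of metathesis. Oxidative cleavage of the allyl double bond (OsO4 cat., NaIO4, 2,6-lutidine, dioxane/water) should give 2-(3-formyl-2-hydroxy-6-methoxyphenyl)acetaldehyde F3, which stands in equilibrium with its cyclic hemiacetal. Wittig reaction with the stabilised ylide methyl 2-(triphenylphosphoranylidene)propanoate (CH2Cl2, rt) should then give 6 with E selectivity. The aliphatic aldehyde reacts at room temperature, whereas the chelated, electron-rich aryl aldehyde should not.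

3. Step 4. What may go wrong: conjugate addition of the phenoxide oxygen to the enoate (five-membered ring closure) under the basic hydride conditions, and premature ionisation of the electron-rich benzylic alcohol during isolation.

Fallback: it sets out from 4 and comes back at 7 by changing the order of events, so that phenoxide and enoate never meet under basic conditions. Compound 4 is reduced first (NaBH4, MeOH, 0 °C) to 2-(hydroxymethyl)-5-methoxy-6-(prop-2-en-1-yl)phenol F4. Cross-metathesis of this compound with 5 under the neutral conditions of step 3 then gives 7 directly, purified on triethylamine-deactivated silica.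

Further compounds
F1 | step 7 | racemic methyl (2E)-4-[2-{2-hydroxy-4-[(triisopropylsilyl)oxy]phenyl}-7-methoxy-3,4-dihydro-2H-chromen-8-yl]-2-methylbut-2-enoate | COc1ccc2c(c1C/C=C(\C)C(=O)OC)OC(c1ccc(O[Si](C(C)C)(C(C)C)C(C)C)cc1O)CC2
F2 | step 7 | methyl (2E)-4-[(2R)-2-{2-hydroxy-4-[(triisopropylsilyl)oxy]phenyl}-7-methoxy-3,4-dihydro-2H-chromen-8-yl]-2-methylbut-2-enoate | COc1ccc2c(c1C/C=C(\C)C(=O)OC)O[C@@H](c1ccc(O[Si](C(C)C)(C(C)C)C(C)C)cc1O)CC2
F3 | step 3 | 2-(3-formyl-2-hydroxy-6-methoxyphenyl)acetaldehyde | COc1ccc(C=O)c(O)c1CC=O
F4 | step 4 | 2-(hydroxymethyl)-5-methoxy-6-(prop-2-en-1-yl)phenol | COc1ccc(CO)c(O)c1CC=C
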